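Slowness is not what ended the two earlier runs. Friday's target stands at 51.9% after 5.00 d and at 52.2% after 15.0 d, and Wednesday's stands at 70.0% after 8.00 d and at 70.4% after 15.0 d. Both runs have gone flat in less time than the 20 d allowed, so the question is what the end state must be.

| setting | Friday's | Wednesday's | spring | dusk | dawn | summer |
|---|---|---|---|---|---|---|
| substrate | 0.094 M | 0.094 M | 0.094 M | 0.094 M | 0.094 M | 0.094 M |
| coupling partner | 0.054 M | 0.46 M | 0.0400 M | 0.0800 M | 0.150 M | 0.300 M |
| free catalyst | 8.9 mM | 8.9 mM | 8.9 mM | 8.9 mM | 8.9 mM | 8.9 mM |
| remark | run made earlier | run made earlier |  |  |  |  |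
| time |  |  | 20 d | 20 d | 20 d | 20 d |

| run | time / d | target / % |
|---|---|---|
| Friday's | 1.04 | 28.3 |
| Friday's | 1.67 | 38.6 |
| Friday's | 3.00 | 48.9 |
| Friday's | 5.00 | 51.9 |
| Friday's | 8.00 | 52.0 |
| Friday's | 15.0 | 52.2 |
| Wednesday's | 2.50 | 62.4 |
| Wednesday's | 5.00 | 69.4 |
| Wednesday's | 8.00 | 70.0 |
| Wednesday's | 10.0 | 70.2 |
| Wednesday's | 12.0 | 69.9 |
| Wednesday's | 15.0 | 70.4 |

(standard deviation of a reading: 0.3 percentage points)

- reactions considered so far: substrate + free catalyst -> free catalyst + open intermediate; free catalyst + open intermediate <-> catalyst intermediate; coupling partner + catalyst intermediate -> free catalyst + target; substrate + coupling partner -> uncatalysed product; free catalyst -> spent catalyst A; substrate + free catalyst -> spent catalyst B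
- "hardly changes" means that all values lie within two and a half points (for a concentration: within two and a half percent of the largest)

- [target] at the end for spring, dusk, dawn, summer, in this order
- how that number moves from the first to the last of them (falls, then rises / hardly changes / rises all the way / falls all the way / rises, then falls)

Two of us argued over this row.

I held the limiting-reagent view. Friday's last reading, set against the partner charged there, comes to 0.909, and I call this ratio, read with the scatter of that reading, the partner return: target finally made per coupling partner charged. Spring and dusk charge less partner than substrate, so I multiplied the return by the partner charge and got 0.0363 M for spring and 0.0727 M for dusk. Dawn and summer charge more partner than substrate, so I put the same return on the substrate charge and got 0.0854 M for both. Wednesday's lower 0.0662 M I set aside, since its partner charge lies above summer's. My row climbs and then stays level.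

My colleague's forecast reads 0.0365 M, 0.068 M, 0.076 M and 0.072 M, so it rises, then falls. The ground given was this: “At high charge, the background reaction steals substrate as partner rises”. We parted most widely at summer, where I stood higher than the forecast.

The flasks end at 0.0365 M, 0.0734 M, 0.0819 M and 0.0733 M: the row rises, then falls, as the forecast said, and it turns at 0.10 M, with summer below dawn.

    substrate + free catalyst → free catalyst + open intermediate (k = 31.5 L mol⁻¹ h⁻¹)
    free catalyst + open intermediate ⇌ catalyst intermediate (K = 14.0 L mol⁻¹, k = 4.96 L mol⁻¹ h⁻¹)
    coupling partner + catalyst intermediate → free catalyst + target (k = 15.8 L mol⁻¹ h⁻¹)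
    substrate + coupling partner → uncatalysed product (k = 0.253 L mol⁻¹ h⁻¹)
    free catalyst → spent catalyst A (k = 1.19 × 10⁻⁵ h⁻¹)
    substrate + free catalyst → spent catalyst B (k = 0.243 L mol⁻¹ h⁻¹)

My view keeps spring and dusk, whose partner charges stand below that turn. The partner return gave 0.0363 M for spring against 0.0365 M, and 0.0727 M for dusk against 0.0734 M, where the forecast had 0.068 M. In spring, at 0.107 d, open intermediate is made 9.54 times faster than it is used up, each step taken net, and at the end 53.1% of the substrate charged stands as open intermediate, with 0% of the coupling partner left.

The runs come from a simulation from invented constants; the scatter is artificial.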